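**Plan**

1. Numbering is that of isochroman-1-one (C1 lactone carbonyl, O2, C3 stereocentre, C4, C4a, C5 to C8, C8a; OH on C8). The enabling feature: O2, C3, C4, C4a, C5 and C6 are the six ring atoms of a masked (2R)-2-alkyl-2,3-dihydropyran-4-one (ring oxygen = O2, ketone carbon = C4a, enol-ether carbon = C6), and C7, C8, C8a and C1 with their two oxygens are a methyl acetoacetate unit.
2. Retrosynthesis: C1–O2, C4a–C8a and C6–C7 are cut together (lactone, aldol and conjugate-addition bonds) to give that dihydropyranone and an acetoacetate bis-silyl dienol ether. Then C3–C4 and O2–C6 are cut (hetero-Diels–Alder) to give (7Z)-hexadec-7-enal, and finally the C8–C9 bond of the C16 chain (acetylide alkylation).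
3. Forward: the C16 chain is joined first (alkylation, Lindlar semi-hydrogenation, oxidation), the pyranone ring is built second, and in the last step that ring is opened while the benzene ring and then the lactone ring close.
4. Stereochemistry: C3 is set once, by the (S)-BINOL–Ti(OiPr)4 catalyst in the hetero-Diels–Alder step, and no later step makes or breaks a bond at it. The Z-alkene comes from syn addition of hydrogen to the alkyne.

Key step: step 7

Remark: the enol-ether geometries of 10 and 11 are lost in the next step and are left undefined; 13 is drawn as the 2,6-trans adduct expected from axial attack (its epimer would give the same arene); (S)-BINOL is chosen because (S)-BINOL–Ti(OiPr)4 directs nucleophiles to the Si face of unbranched aldehydes in the related allylation, and this sense should be confirmed by Mosher ester analysis of 7 from a small run stopped before the acid treatment.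

**Route**

Step 1
Reactants: 1 oct-7-yn-1-ol, 2 1-bromooctane
Product: 3 hexadec-7-yn-1-ol
Conditions: n-BuLi (2.1 equiv), THF, −78 → 0 °C; DMPU, 2 (1.1 equiv), 0 → 20 °C; aq. NH4Cl
Reagents that add atoms: none
Why: Double deprotonation gives the alkoxide–acetylide dianion, whose carbon terminus is alkylated by the primary bromide in the dipolar cosolvent (SN2 acetylide alkylation), the lithium alkoxide being much the poorer nucleophile.

Step 2
Reactants: 3 hexadec-7-yn-1-ol
Product: 4 (7Z)-hexadec-7-en-1-ol
Conditions: H2 (1 atm), Pd/CaCO3 poisoned with Pb(OAc)2, quinoline, hexane/EtOAc, 20 °C, stopped after 1 equiv H2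
Reagents that add atoms: none
Why: Lindlar semi-hydrogenation delivers both hydrogens to the same face of the alkyne on the poisoned palladium surface and should stop at the alkene, which fixes the Z geometry.

Step 3
Reactants: 4 (7Z)-hexadec-7-en-1-ol
Product: 5 (7Z)-hexadec-7-enal
Conditions: TEMPO (10 mol %), PhI(OAc)2 (1.1 equiv), CH2Cl2, 20 °C
Reagents that add atoms: none
Why: Oxoammonium (TEMPO) oxidation with PhI(OAc)2 as terminal oxidant takes a primary alcohol to the aldehyde without over-oxidation and without touching or isomerising the remote Z-alkene.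

Step 4
Reactants: 5 (7Z)-hexadec-7-enal, 6 (E)-1-methoxy-3-(trimethylsilyloxy)buta-1,3-diene
Product: 8 (2R)-2-[(6Z)-pentadec-6-en-1-yl]-2,3-dihydro-4H-pyran-4-one, via aldol adduct 7 (not isolated)
Conditions: (S)-BINOL (20 mol %), Ti(OiPr)4 (10 mol %), CF3CO2H (trace), 4 Å MS, Et2O; 5, 6 (1.2 equiv), −20 °C; then CF3CO2H, CH2Cl2, 0 °C
Reagents that add atoms: none
Why: BINOL–Ti(OiPr)4-catalysed Mukaiyama aldol addition of the diene terminus to the aldehyde, followed by acid-induced oxa-Michael closure and loss of methanol (a formal hetero-Diels–Alder reaction well established for unbranched aliphatic aldehydes); the chiral titanium complex should shield the Re face so that the diene adds to the Si face and sets the (R) centre that becomes C3.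

Step 5
Reactants: 9 methyl acetoacetate
Product: 10 methyl 3-(trimethylsilyloxy)but-2-enoate
Conditions: Me3SiCl (1.5 equiv), NEt3 (1.6 equiv), hexane, 20 °C; filtration, distillation
Reagents that add atoms: chlorotrimethylsilane, C[Si](C)(C)Cl
Why: The readily enolised β-keto ester is O-silylated by Me3SiCl and NEt3 (silyl enol ether formation).

Step 6
Reactants: 10 methyl 3-(trimethylsilyloxy)but-2-enoate
Product: 11 1-methoxy-1,3-bis(trimethylsilyloxy)buta-1,3-diene
Conditions: LDA (1.1 equiv), THF, −78 °C; Me3SiCl (1.2 equiv), −78 → 20 °C; hexane, filtration under argon, used at once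
Reagents that add atoms: chlorotrimethylsilane, C[Si](C)(C)Cl
Why: LDA removes the γ-proton of the β-silyloxy enoate and the extended ester enolate is O-silylated at low temperature (standard two-stage preparation of acetoacetate bis-silyl dienol ethers).

Step 7
Reactants: 8 (2R)-2-[(6Z)-pentadec-6-en-1-yl]-2,3-dihydro-4H-pyran-4-one, 11 1-methoxy-1,3-bis(trimethylsilyloxy)buta-1,3-diene
Product: 16 (3R)-8-hydroxy-3-[(6Z)-pentadec-6-en-1-yl]isochroman-1-one, via silyloxydihydropyrylium triflate 12 (not isolated), via tetrahydropyranone keto ester 13 (not isolated), via open-chain hydroxy enedione 14 (not isolated), via hydroxy salicylate ester 15 (not isolated)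
Conditions: Me3SiOTf (1.2 equiv), CH2Cl2, 0 °C; 11 (1.5 equiv), −78 → 0 °C; then EtOH, NEt3 (4 equiv), 20 → 50 °C; 1 M HCl work-up
Reagents that add atoms: none
Why: Proposed new method: Me3SiOTf should turn the vinylogous ester 8 into the 4-silyloxy-2,3-dihydropyrylium ion 12, to whose C6 the terminal carbon of 11 adds (Mukaiyama–Michael addition, C6–C7) to give after ethanolysis the keto ester 13, from which NEt3 is expected to expel the ring oxygen at C6 by E1cB elimination to give 14, the C5=C6 geometry equilibrating through the extended enolate of the doubly activated C7 methylene. The closest known reaction type is the domino Michael, retro-Michael, aldol and lactonisation sequence of chromones with 1,3-bis(silyloxy)buta-1,3-dienes that gives 7-hydroxybenzo[c]chromen-6-ones, and its open-chain relative is the [3+3] salicylate synthesis from the same dienes and β-alkoxy enones; new here is a monocyclic dihydropyranone that must release a secondary alkoxide instead of a phenoxide. The benzene ring closes by 6-(enolexo)-exo-trig aldol addition of the active methylene C8a to the C4a ketone, followed by loss of water and enolisation of the C8 ketone to the phenol 15, and the lactone ring closes by 6-exo-trig acyl substitution of the freed C3 hydroxyl on the ester carbon C1 with loss of methanol, completed by the acidic work-up. No stereocentre is created, since the transient C6 centre of 13 (trans to C3 by axial attack) becomes an arene carbon, and no bond to C3 is made or broken, so it keeps the (R) configuration of 8. The selectivity required is ring opening at C6–O and not at C3–O2, which would pass through an enone and erode C3; the substrate secures it because C6 is β to both the C4a and the C8 ketone and because only this opening feeds the irreversible aromatisation. A direct aldol of C8a onto C4a in 13 ahead of ring opening would lead to 15 by the same C6–O elimination, so both orders of events converge.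

**Compound list**

1 | oct-7-yn-1-ol | C#CCCCCCCO | starting material
2 | 1-bromooctane | CCCCCCCCBr | starting material
3 | hexadec-7-yn-1-ol | CCCCCCCCC#CCCCCCCO | intermediate
4 | (7Z)-hexadec-7-en-1-ol | CCCCCCCC/C=C\CCCCCCO | intermediate
5 | (7Z)-hexadec-7-enal | CCCCCCCC/C=C\CCCCCC=O | intermediate
6 | (E)-1-methoxy-3-(trimethylsilyloxy)buta-1,3-diene | CO/C=C/C(=C)O[Si](C)(C)C | starting material
7 | (1E,5R,11Z)-5-hydroxy-1-methoxyicosa-1,11-dien-3-one (aldol adduct, drawn as the free carbinol) | CCCCCCCC/C=C\CCCCC[C@@H](O)CC(=O)/C=C/OC | intermediate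
8 | (2R)-2-[(6Z)-pentadec-6-en-1-yl]-2,3-dihydro-4H-pyran-4-one | CCCCCCCC/C=C\CCCCC[C@@H]1CC(=O)C=CO1 | intermediate
9 | methyl acetoacetate | COC(=O)CC(C)=O | starting material
10 | methyl 3-(trimethylsilyloxy)but-2-enoate (E/Z mixture) | COC(=O)C=C(C)O[Si](C)(C)C | intermediate
11 | 1-methoxy-1,3-bis(trimethylsilyloxy)buta-1,3-diene (ketene acetal geometry undefined) | C=C(O[Si](C)(C)C)C=C(OC)O[Si](C)(C)C | intermediate
12 | (2R)-2-[(6Z)-pentadec-6-en-1-yl]-4-(trimethylsilyloxy)-2,3-dihydropyrylium trifluoromethanesulfonate | CCCCCCCC/C=C\CCCCC[C@@H]1CC(O[Si](C)(C)C)=CC=[O+]1.[O-]S(=O)(=O)C(F)(F)F | intermediate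
13 | methyl 3-oxo-4-{(2S,6R)-4-oxo-6-[(6Z)-pentadec-6-en-1-yl]oxan-2-yl}butanoate (2,6-trans; first formed as its silyl enol ether) | CCCCCCCC/C=C\CCCCC[C@@H]1CC(=O)C[C@@H](CC(=O)CC(=O)OC)O1 | intermediate
14 | methyl (5E,9R,15Z)-9-hydroxy-3,7-dioxotetracosa-5,15-dienoate | CCCCCCCC/C=C\CCCCC[C@@H](O)CC(=O)/C=C/CC(=O)CC(=O)OC | intermediate
15 | methyl 2-hydroxy-6-[(2R,8Z)-2-hydroxyheptadec-8-en-1-yl]benzoate | CCCCCCCC/C=C\CCCCC[C@@H](O)Cc1cccc(O)c1C(=O)OC | intermediate
16 | (3R)-8-hydroxy-3-[(6Z)-pentadec-6-en-1-yl]isochroman-1-one | CCCCCCCC/C=C\CCCCC[C@@H]1Cc2cccc(O)c2C(=O)O1 | target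

**Count**

Total step count: 7. Longest linear sequence: 5 steps (1, 2, 3, 4, 7); the diene branch (steps 5 and 6) joins at step 7.

**Steps most likely to fail**

Step 7. The base stage may stall at the Michael adduct, because expelling a secondary alkoxide is far less favourable than expelling the phenoxide of the chromone precedent. Slow opening would also give time for cleavage on the C3–O2 side and erosion of the configuration at C3. Incomplete lactonisation is only a matter of conditions (brief warming with catalytic TsOH in toluene). The fallback gives up the ring transformation and uses the established open-chain benzannulation, in which methoxide is the leaving group. It sets out from 5 and 6: step 4 is stopped before the acid treatment so that 7 is isolated. Silylation (t-BuMe2SiCl, imidazole, DMF) would give (1E,5R,11Z)-5-(tert-butyldimethylsilyloxy)-1-methoxyicosa-1,11-dien-3-one F1. The known TiCl4-mediated [3+3] cyclocondensation of 11 with acyclic β-alkoxy enones (CH2Cl2, −78 → 20 °C) would then give methyl 2-[(2R,8Z)-2-(tert-butyldimethylsilyloxy)heptadec-8-en-1-yl]-6-hydroxybenzoate F2, the diene terminus adding to the methoxy-bearing carbon and the central carbon to the ketone. HF·pyridine in THF would free the carbinol, rejoining the route at 15, which closes to 16 on warming with catalytic TsOH in toluene.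

Step 4. Facial discrimination by the titanium catalyst may be insufficient for an unbranched aliphatic aldehyde, or the sense may be opposite to the one assumed, and the enolisable aldehyde may be lost to self-condensation. The fallback sets the centre by hydrogenation, whose sense is secure, and builds the pyranone from a hydroxy ynone. It sets out from 5: Roskamp homologation (methyl diazoacetate, SnCl2, CH2Cl2) would give methyl (9Z)-3-oxooctadec-9-enoate F3. Noyori hydrogenation (H2, RuCl2[(R)-BINAP], MeOH), which reduces β-keto esters but leaves isolated alkenes alone, would give methyl (3R,9Z)-3-hydroxyoctadec-9-enoate F4. MeNHOMe·HCl with i-PrMgCl would give (3R,9Z)-3-hydroxy-N-methoxy-N-methyloctadec-9-enamide F5, and excess ethynylmagnesium bromide would give (5R,11Z)-5-hydroxyicos-11-en-1-yn-3-one F6. AgOTf-catalysed 6-endo-dig oxa-Michael cyclisation would return to the route at 8.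

Step 1. The dianion may be alkylated in part on oxygen, the bromide may be lost by elimination, or conversion may stay incomplete. The fallback replaces the dianion by a protected mono-anion. It sets out from 1: 3,4-dihydro-2H-pyran with catalytic PPTS would give 2-(oct-7-yn-1-yloxy)oxane F7. Deprotonation with n-BuLi and alkylation with 2 in THF/DMPU would give 2-(hexadec-7-yn-1-yloxy)oxane F8. PPTS in methanol would remove the acetal and return to the route at 3.

**Further compounds**

F1 | step 7 | (1E,5R,11Z)-5-(tert-butyldimethylsilyloxy)-1-methoxyicosa-1,11-dien-3-one | CCCCCCCC/C=C\CCCCC[C@@H](O[Si](C)(C)C(C)(C)C)CC(=O)/C=C/OC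
F2 | step 7 | methyl 2-[(2R,8Z)-2-(tert-butyldimethylsilyloxy)heptadec-8-en-1-yl]-6-hydroxybenzoate | CCCCCCCC/C=C\CCCCC[C@@H](O[Si](C)(C)C(C)(C)C)Cc1cccc(O)c1C(=O)OC
F3 | step 4 | methyl (9Z)-3-oxooctadec-9-enoate | CCCCCCCC/C=C\CCCCCC(=O)CC(=O)OC
F4 | step 4 | methyl (3R,9Z)-3-hydroxyoctadec-9-enoate | CCCCCCCC/C=C\CCCCC[C@@H](O)CC(=O)OC
F5 | step 4 | (3R,9Z)-3-hydroxy-N-methoxy-N-methyloctadec-9-enamide | CCCCCCCC/C=C\CCCCC[C@@H](O)CC(=O)N(C)OC
F6 | step 4 | (5R,11Z)-5-hydroxyicos-11-en-1-yn-3-one | CCCCCCCC/C=C\CCCCC[C@@H](O)CC(=O)C#C
F7 | step 1 | 2-(oct-7-yn-1-yloxy)oxane (racemic acetal) | C#CCCCCCCOC1CCCCO1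
F8 | step 1 | 2-(hexadec-7-yn-1-yloxy)oxane (racemic acetal) | CCCCCCCCC#CCCCCCCOC1CCCCO1
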